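**Strategy.** The route rests on making the bond between pyranone C2 and C1′ of the para-hydroxyphenyl ring (ring B) in a three-component carbonylative annulation. C2 is an acyl-level carbon flanked by O1 of ring A and enolic C3, and stands 1,3 to the C4 carbonyl, so it can come from carbon monoxide. Palladium joins an aryl iodide, CO and an ortho-hydroxyacetophenone, and base-induced acyl transfer plus cyclodehydration build ring C in the same pot. The precursor is 2-hydroxy-4,5,6-tris(benzyloxy)acetophenone plus 1-(benzyloxy)-4-iodobenzene. The flavone is then hydroxylated at C3, sulfated on this only free hydroxyl and debenzylated.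

Key step: step 3

Remark: the target has no stereocentre and is achiral, so no enantiocontrol is needed. It is taken as the free hydrogen sulfate as drawn; sulfate 12 is drawn in its acid form although it would be handled as its pyridinium salt.

Step 1
Reactants: 1 3,4,5-tris(benzyloxy)benzaldehyde
Product: 3 3,4,5-tris(benzyloxy)phenol, via aryl formate 2 (not isolated)
Conditions: mCPBA, CH2Cl2, 0 °C to rt; then cat. K2CO3, MeOH, rt
Reagents that add atoms: mCPBA (3-chloroperoxybenzoic acid), O=C(OO)c1cccc(Cl)c1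
Why: Baeyer–Villiger (Dakin-type) oxidation, in which the electron-rich trialkoxyaryl group migrates in preference to hydride to give the aryl formate, which mild methanolysis cleaves while the benzyl ethers stay untouched.

Step 2
Reactants: 3 3,4,5-tris(benzyloxy)phenol
Product: 5 1-[2-hydroxy-4,5,6-tris(benzyloxy)phenyl]ethanone, via O-acetylated ketone 4 (not isolated)
Conditions: AcOH, TFAA, cat. H3PO4, CH2Cl2, 0 °C to rt; then K2CO3, MeOH, rt
Reagents that add atoms: acetic acid, CC(=O)O
Why: Friedel–Crafts acylation by the mixed anhydride acetyl trifluoroacetate at the only free ring positions (C2/C6, equivalent, ortho/para to two benzyloxy groups), without a metal Lewis acid that would cleave benzyl ethers; the methanolysis removes the phenolic O-acetyl group.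

Step 3
Reactants: 5 1-[2-hydroxy-4,5,6-tris(benzyloxy)phenyl]ethanone, 6 1-(benzyloxy)-4-iodobenzene
Product: 9 5,6,7-tris(benzyloxy)-2-[4-(benzyloxy)phenyl]-4H-chromen-4-one, via aryl benzoate 7 (not isolated), via 1,3-diketone 8 (not isolated)
Conditions: CO (5 bar), cat. Pd(OAc)2, cat. dppb, DBU, DMSO, 110 °C; then AcOH, 100 °C
Reagents that add atoms: carbon monoxide, [C-]#[O+]
Why: Pd(0) inserts into the C–I bond of 6 and the arylpalladium species takes up CO, which forges the bond from ring-B C1′ to the carbon that becomes C2; the phenoxide of 5 intercepts the aroylpalladium to give ester 7, DBU then drives a Baker–Venkataraman O→C acyl shift through the ketone enolate (C2–C3 bond) to diketone 8, and the phenol adds to the aroyl carbonyl with loss of water. The closest known reaction type is the palladium-catalysed carbonylative coupling of aryl halides with 2-hydroxyacetophenones to flavones (aryloxycarbonylation, Baker–Venkataraman rearrangement and cyclodehydration in one pot). Ring C closes by 6-exo-trig attack of the phenolic oxygen on the aroyl C=O followed by dehydration of the hemiketal. No stereocentre is created. The step needs mono-carbonylation and acyl capture in preference to hydrodehalogenation or direct O-arylation; CO pressure and the bidentate phosphine favour the acyl complex, regiochemistry is fixed because 5 has a single free phenol and a single enolisable methyl group, and the benzyl ethers are inert.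

Step 4
Reactants: 9 5,6,7-tris(benzyloxy)-2-[4-(benzyloxy)phenyl]-4H-chromen-4-one
Product: 11 5,6,7-tris(benzyloxy)-2-[4-(benzyloxy)phenyl]-3-hydroxy-4H-chromen-4-one, via flavone 2,3-epoxide 10 (not isolated)
Conditions: DMDO (acetone), CH2Cl2, 0 °C to rt; then cat. p-TsOH, CHCl3, rt
Reagents that add atoms: dimethyldioxirane (DMDO), CC1(C)OO1
Why: Epoxidation of the C2=C3 enol-ether bond by DMDO and acid-catalysed opening through the C2 oxocarbenium ion with loss of H-3 (flavone to flavonol oxidation) should leave the 3-OH as the only free hydroxyl; the racemic epoxide stereocentres are erased on isomerisation.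

Step 5
Reactants: 11 5,6,7-tris(benzyloxy)-2-[4-(benzyloxy)phenyl]-3-hydroxy-4H-chromen-4-one
Product: 12 5,6,7-tris(benzyloxy)-2-[4-(benzyloxy)phenyl]-4-oxo-4H-chromen-3-yl hydrogen sulfate
Conditions: SO3·pyridine, pyridine, 50 °C
Reagents that add atoms: sulfur trioxide pyridine complex, O=S(=O)([O-])[n+]1ccccc1
Why: O-sulfation with a sulfur trioxide–amine complex can only occur at the 3-hydroxyl, since all other oxygens are benzylated.

Step 6
Reactants: 12 5,6,7-tris(benzyloxy)-2-[4-(benzyloxy)phenyl]-4-oxo-4H-chromen-3-yl hydrogen sulfate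
Product: 13 5,6,7-trihydroxy-2-(4-hydroxyphenyl)-4-oxo-4H-chromen-3-yl hydrogen sulfate (6-hydroxykaempferol 3-O-sulfate)
Conditions: H2 (1 atm), 10% Pd/C, THF/MeOH, rt, under argon on work-up; then Dowex 50W (H+), H2O/MeOH, 0 °C, lyophilise
Reagents that add atoms: none
Why: Catalytic hydrogenolysis should cleave the four aryl benzyl ethers while the aryl sulfate monoester and the flavonol C2=C3 bond are stable to Pd/H2 at ambient pressure, and cold cation exchange should deliver the hydrogen sulfate form.

**Compound list**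

1 | 3,4,5-tris(benzyloxy)benzaldehyde | O=Cc1cc(OCc2ccccc2)c(OCc2ccccc2)c(OCc2ccccc2)c1 | starting material
2 | 3,4,5-tris(benzyloxy)phenyl formate | O=COc1cc(OCc2ccccc2)c(OCc2ccccc2)c(OCc2ccccc2)c1 | intermediate (not isolated)
3 | 3,4,5-tris(benzyloxy)phenol | Oc1cc(OCc2ccccc2)c(OCc2ccccc2)c(OCc2ccccc2)c1 | intermediate
4 | 2-acetyl-3,4,5-tris(benzyloxy)phenyl acetate | CC(=O)Oc1cc(OCc2ccccc2)c(OCc2ccccc2)c(OCc2ccccc2)c1C(C)=O | intermediate (not isolated)
5 | 1-[2-hydroxy-4,5,6-tris(benzyloxy)phenyl]ethanone | CC(=O)c1c(O)cc(OCc2ccccc2)c(OCc2ccccc2)c1OCc1ccccc1 | intermediate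
6 | 1-(benzyloxy)-4-iodobenzene | Ic1ccc(OCc2ccccc2)cc1 | starting material
7 | 2-acetyl-3,4,5-tris(benzyloxy)phenyl 4-(benzyloxy)benzoate | CC(=O)c1c(OC(=O)c2ccc(OCc3ccccc3)cc2)cc(OCc2ccccc2)c(OCc2ccccc2)c1OCc1ccccc1 | intermediate (not isolated)
8 | 1-[2-hydroxy-4,5,6-tris(benzyloxy)phenyl]-3-[4-(benzyloxy)phenyl]propane-1,3-dione | O=C(CC(=O)c1ccc(OCc2ccccc2)cc1)c1c(O)cc(OCc2ccccc2)c(OCc2ccccc2)c1OCc1ccccc1 | intermediate (not isolated)
9 | 5,6,7-tris(benzyloxy)-2-[4-(benzyloxy)phenyl]-4H-chromen-4-one | O=c1cc(-c2ccc(OCc3ccccc3)cc2)oc2cc(OCc3ccccc3)c(OCc3ccccc3)c(OCc3ccccc3)c12 | intermediate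
10 | 2,3-epoxy-5,6,7-tris(benzyloxy)-2-[4-(benzyloxy)phenyl]chroman-4-one (racemic, cis-fused epoxide) | O=C1C2OC2(c2ccc(OCc3ccccc3)cc2)Oc2cc(OCc3ccccc3)c(OCc3ccccc3)c(OCc3ccccc3)c21 | intermediate (not isolated)
11 | 5,6,7-tris(benzyloxy)-2-[4-(benzyloxy)phenyl]-3-hydroxy-4H-chromen-4-one | O=c1c(O)c(-c2ccc(OCc3ccccc3)cc2)oc2cc(OCc3ccccc3)c(OCc3ccccc3)c(OCc3ccccc3)c12 | intermediate
12 | 5,6,7-tris(benzyloxy)-2-[4-(benzyloxy)phenyl]-4-oxo-4H-chromen-3-yl hydrogen sulfate | O=c1c(OS(=O)(=O)O)c(-c2ccc(OCc3ccccc3)cc2)oc2cc(OCc3ccccc3)c(OCc3ccccc3)c(OCc3ccccc3)c12 | intermediate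
13 | 5,6,7-trihydroxy-2-(4-hydroxyphenyl)-4-oxo-4H-chromen-3-yl hydrogen sulfate | O=c1c(OS(=O)(=O)O)c(-c2ccc(O)cc2)oc2cc(O)c(O)c(O)c12 | target

**Step count.** Total steps: 6. Longest linear sequence: 6 steps (1 to 13).

**Steps most likely to fail**

Step 3 (key step). Acyl capture and the O→C acyl shift may be slow at the hindered, di-ortho-substituted ketone, so that hydrodehalogenation of the iodide or catalyst deactivation competes. The peri benzyl ether may also be partly lost during the acidic cyclodehydration. The fallback sets out from ketone 5 and returns at flavone 9, forming the same C2–C1′ bond by cross-coupling. Condensation of 5 with DMF-DMA (toluene, 90 °C) should give the enaminone (E)-3-(dimethylamino)-1-[2-hydroxy-4,5,6-tris(benzyloxy)phenyl]prop-2-en-1-one F1. Acid (HCl, CH2Cl2) should close it to 5,6,7-tris(benzyloxy)-4H-chromen-4-one F2. C2–H zincation with TMPZnCl·LiCl (THF, 25 °C, no added Lewis acid) should give [5,6,7-tris(benzyloxy)-4-oxo-4H-chromen-2-yl]zinc chloride F3. Negishi coupling with iodide 6 (Pd(dba)2, tri(2-furyl)phosphine, THF) would then deliver 9.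

Step 2. Acid-promoted debenzylation or C-benzyl migration on the very electron-rich ring may compete, or the reaction may stall at O-acylation. The fallback sets out from phenol 3 and returns at ketone 5 by a formylation, addition and oxidation sequence. Magnesium-mediated ortho-formylation (MgCl2, Et3N, paraformaldehyde, MeCN, reflux) should give 2-hydroxy-4,5,6-tris(benzyloxy)benzaldehyde F4. Addition of MeMgBr (THF, 0 °C) should give racemic 2-(1-hydroxyethyl)-3,4,5-tris(benzyloxy)phenol F5. Benzylic oxidation with MnO2 (CH2Cl2, rt) would then give 5.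

Step 4. Oxidation at the benzylic CH2 groups or on the electron-rich rings may compete with the slow epoxidation of the conjugated C2=C3 bond, and the epoxide may isomerise incompletely. The fallback sets out from flavone 9 and returns at flavonol 11 by metalation and borylation. Deprotonation at C3 with LDA (THF, −78 °C) should give 3-lithio-5,6,7-tris(benzyloxy)-2-[4-(benzyloxy)phenyl]-4H-chromen-4-one F6. Trapping with B(OMe)3 should give dimethyl {5,6,7-tris(benzyloxy)-2-[4-(benzyloxy)phenyl]-4-oxo-4H-chromen-3-yl}boronate F7. Oxidation with H2O2/AcOH would then give 11.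

**Further compounds**

F1 | step 3 | (E)-3-(dimethylamino)-1-[2-hydroxy-4,5,6-tris(benzyloxy)phenyl]prop-2-en-1-one | CN(C)/C=C/C(=O)c1c(O)cc(OCc2ccccc2)c(OCc2ccccc2)c1OCc1ccccc1
F2 | step 3 | 5,6,7-tris(benzyloxy)-4H-chromen-4-one | O=c1ccoc2cc(OCc3ccccc3)c(OCc3ccccc3)c(OCc3ccccc3)c12
F3 | step 3 | [5,6,7-tris(benzyloxy)-4-oxo-4H-chromen-2-yl]zinc chloride | Cl[Zn]c1cc(=O)c2c(OCc3ccccc3)c(OCc3ccccc3)c(OCc3ccccc3)cc2o1
F4 | step 2 | 2-hydroxy-4,5,6-tris(benzyloxy)benzaldehyde | O=Cc1c(O)cc(OCc2ccccc2)c(OCc2ccccc2)c1OCc1ccccc1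
F5 | step 2 | 2-(1-hydroxyethyl)-3,4,5-tris(benzyloxy)phenol (racemic) | CC(O)c1c(O)cc(OCc2ccccc2)c(OCc2ccccc2)c1OCc1ccccc1
F6 | step 4 | 3-lithio-5,6,7-tris(benzyloxy)-2-[4-(benzyloxy)phenyl]-4H-chromen-4-one | [Li]c1c(-c2ccc(OCc3ccccc3)cc2)oc2cc(OCc3ccccc3)c(OCc3ccccc3)c(OCc3ccccc3)c2c1=O
F7 | step 4 | dimethyl {5,6,7-tris(benzyloxy)-2-[4-(benzyloxy)phenyl]-4-oxo-4H-chromen-3-yl}boronate | COB(OC)c1c(-c2ccc(OCc3ccccc3)cc2)oc2cc(OCc3ccccc3)c(OCc3ccccc3)c(OCc3ccccc3)c2c1=O
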